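**Retrosynthetic overview**
1. Target 16 is cut at C7=C8 (Wittig) to epoxy aldehyde 14, which comes from silyl ether 12 by desilylation and oxidation.
2. The strategy rests on the oxirane of the 7-oxabicyclo[4.1.0]heptane core: its oxygen bridges C5 and C6 while the neighbouring C4 is a bare CH2, so 12 is the C6 hydroxyl of tertiary allylic alcohol 11 added across its C4=C5 bond (cobalt-hydride cycloisomerisation).
3. 11 comes from allylic sulfoxide 9 by Mislow–Evans transposition (C4–S to C6–O, trans to the C3 myristate), 9 from trans hydroxy sulfide 6, and 6 from vinyl oxirane 4 and thiophenol 5.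
4. 4 comes from safranal 1 by reduction, silylation and Jacobsen–Katsuki epoxidation of the C3=C4 bond, the only step with external asymmetric induction; C4, C6 and C5 are then relayed from C3.
5. Ring order: the carbocycle is bought with safranal; a temporary C3–C4 oxirane is made in step 3 and opened in step 4; the C5–C6 oxirane, the only ring built to stay, is closed in step 8.

Key step: step 8

Numbering used in the text (ionone numbering): C1 = C(CH3)2, C2 = CH2, C3 = carbon bearing the myristate, C4, C5 = carbon bearing the ring methyl, C6 = carbon bearing the one-carbon substituent C7 (later the enone chain). The target is the (3S,5R,6S) isomer, with the oxirane trans to the ester.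

Assumption: the sense of induction in step 3 is assigned by analogy with indene and 1,2-dihydronaphthalene; if the diene responded in the opposite sense, the (S,S)-ligand would be used and nothing else would change.

Step 1
Reactants: 1 safranal (2,6,6-trimethylcyclohexa-1,3-diene-1-carbaldehyde)
Product: 2 (2,6,6-trimethylcyclohexa-1,3-dien-1-yl)methanol
Conditions: NaBH4, CeCl3·7H2O, MeOH, 0 °C
Reagents that add atoms: none
Why: Luche reduction delivers hydride 1,2 to the hindered dienal carbonyl and leaves the diene untouched; no stereocentre is formed.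

Step 2
Reactants: 2 (2,6,6-trimethylcyclohexa-1,3-dien-1-yl)methanol
Product: 3 tert-butyl(dimethyl)[(2,6,6-trimethylcyclohexa-1,3-dien-1-yl)methoxy]silane
Conditions: TBSCl, imidazole, DMF, 0 °C to rt
Reagents that add atoms: tert-butyldimethylsilyl chloride (TBSCl), CC(C)(C)[Si](C)(C)Cl
Why: Standard silylation of the primary allylic alcohol masks C7–OH for the oxidations and the key step.

Step 3
Reactants: 3 tert-butyl(dimethyl)[(2,6,6-trimethylcyclohexa-1,3-dien-1-yl)methoxy]silane
Product: 4 tert-butyl(dimethyl){[(1R,6S)-2,4,4-trimethyl-7-oxabicyclo[4.1.0]hept-2-en-3-yl]methoxy}silane (3S,4R oxirane in the numbering above)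
Conditions: (R,R)-N,N'-bis(3,5-di-tert-butylsalicylidene)-1,2-cyclohexanediaminomanganese chloride (trivalent manganese, 5 mol %), 4-phenylpyridine N-oxide, NaOCl (aq., pH 11.3), CH2Cl2, 0 °C; crude product used directly
Reagents that add atoms: sodium hypochlorite, [Na+].[O-]Cl
Why: Jacobsen–Katsuki epoxidation attacks the unhindered terminus C3 of the cis-disubstituted conjugated alkene side-on, the tetrasubstituted C5=C6 bond being too hindered, and the (R,R)-ligand is expected to place the oxygen on the face that gives 3S,4R.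

Step 4
Reactants: 4 vinyl oxirane (tert-butyl(dimethyl){[(1R,6S)-2,4,4-trimethyl-7-oxabicyclo[4.1.0]hept-2-en-3-yl]methoxy}silane); 5 thiophenol
Product: 6 (1S,2S)-4-({[tert-butyl(dimethyl)silyl]oxy}methyl)-3,5,5-trimethyl-2-(phenylsulfanyl)cyclohex-3-en-1-ol
Conditions: PhSH, Et3N, MeOH, 0 °C to rt
Reagents that add atoms: thiophenol (5), Sc1ccccc1
Why: Thiolate opening of the vinyl oxirane (SN2) occurs at the allylic carbon C4 with inversion, C6 being blocked for SN2' attack and C3 shielded by the axial C1 methyl, so C3–OH and C4–SPh come out trans and C3 keeps its configuration.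

Step 5
Reactants: 6 (1S,2S)-4-({[tert-butyl(dimethyl)silyl]oxy}methyl)-3,5,5-trimethyl-2-(phenylsulfanyl)cyclohex-3-en-1-ol; 7 myristoyl chloride (tetradecanoyl chloride)
Product: 8 (1S,2S)-4-({[tert-butyl(dimethyl)silyl]oxy}methyl)-3,5,5-trimethyl-2-(phenylsulfanyl)cyclohex-3-en-1-yl tetradecanoate
Conditions: pyridine, DMAP (cat.), CH2Cl2, 0 °C to rt
Reagents that add atoms: myristoyl chloride (7), CCCCCCCCCCCCCC(=O)Cl
Why: DMAP-catalysed O-acylation of the secondary alcohol with the acid chloride touches no stereocentre.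

Step 6
Reactants: 8 (1S,2S)-4-({[tert-butyl(dimethyl)silyl]oxy}methyl)-3,5,5-trimethyl-2-(phenylsulfanyl)cyclohex-3-en-1-yl tetradecanoate
Product: 9 (1S,2S)-2-(benzenesulfinyl)-4-({[tert-butyl(dimethyl)silyl]oxy}methyl)-3,5,5-trimethylcyclohex-3-en-1-yl tetradecanoate (both epimers at sulfur, used crude)
Conditions: mCPBA (1.0 equiv), CH2Cl2, −78 °C; aq. NaHCO3/Na2S2O3 work-up
Reagents that add atoms: meta-chloroperbenzoic acid (mCPBA), O=C(OO)c1cccc(Cl)c1
Why: Electrophilic sulfide oxidation is far faster at −78 °C than epoxidation of the tetrasubstituted alkene and stops at the sulfoxide with one equivalent; both sulfur epimers converge in the next step.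

Step 7
Reactants: 9 (1S,2S)-2-(benzenesulfinyl)-4-({[tert-butyl(dimethyl)silyl]oxy}methyl)-3,5,5-trimethylcyclohex-3-en-1-yl tetradecanoate
Product: 11 (1S,4S)-4-({[tert-butyl(dimethyl)silyl]oxy}methyl)-4-hydroxy-3,5,5-trimethylcyclohex-2-en-1-yl tetradecanoate, via allylic benzenesulfenate 10 (not isolated)
Conditions: P(OMe)3, MeOH, rt to 45 °C
Reagents that add atoms: none
Why: In the Mislow–Evans rearrangement the allylic sulfoxide equilibrates with the sulfenate by a suprafacial [2,3]-sigmatropic shift that delivers oxygen to C6 on the face C4–S occupied (trans to the C3 ester), and trimethyl phosphite cleaves the S–O bond irreversibly, which sets C6.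

Step 8
Reactants: 11 (1S,4S)-4-({[tert-butyl(dimethyl)silyl]oxy}methyl)-4-hydroxy-3,5,5-trimethylcyclohex-2-en-1-yl tetradecanoate
Product: 12 (1R,4S,6R)-1-({[tert-butyl(dimethyl)silyl]oxy}methyl)-2,2,6-trimethyl-7-oxabicyclo[4.1.0]heptan-4-yl tetradecanoate
Conditions: N,N'-bis(3,5-di-tert-butylsalicylidene)ethane-1,2-diaminocobalt (divalent cobalt, 5 mol %), N-fluoro-2,4,6-trimethylpyridinium tetrafluoroborate (1.2 equiv), PhSiH3 (1.2 equiv), acetone, 0 °C to rt
Reagents that add atoms: none
Why: Proposed new method: the N-fluoropyridinium salt and PhSiH3 turn the cobalt catalyst into a trivalent cobalt hydride, which hands a hydrogen atom to the less substituted alkene carbon C4; the tertiary C5 radical so formed is oxidised, directly or by way of a tetravalent alkylcobalt, to a cation equivalent that the neighbouring C6 hydroxyl traps with loss of a proton to collidine. The closest known reaction type is the cobalt-salen hydrogen-atom-transfer radical–polar crossover hydroalkoxylation of alkenols, including the cycloisomerisation of tertiary allylic alcohols bearing 1,1-disubstituted alkenes to epoxides; a ring-embedded trisubstituted alkene has not been shown. The oxirane closes in the 3-exo-tet mode by O–C5 bond formation. The new stereocentre C5 is fixed by C6, because the oxygen can reach C5 only on the ring face on which it already stands, which puts the C5 methyl cis to C7 and the oxirane trans to the C3 ester; a cobalt bound on the wrong face is released again by reversible homolysis. The step needs Markovnikov hydrogen-atom transfer, secured by the tertiary against secondary radical at the trisubstituted alkene, and closure ahead of a 1,2-shift of C1 to C5 (ring contraction), of alkene migration and of oxirane opening, for which the adjacent hydroxyl, the near-neutral collidine-buffered medium and the low temperature are relied on; the allylic C3 ester and the silyl ether are not ionised under these conditions.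

Step 9
Reactants: 12 (1R,4S,6R)-1-({[tert-butyl(dimethyl)silyl]oxy}methyl)-2,2,6-trimethyl-7-oxabicyclo[4.1.0]heptan-4-yl tetradecanoate
Product: 13 (1R,4S,6R)-1-(hydroxymethyl)-2,2,6-trimethyl-7-oxabicyclo[4.1.0]heptan-4-yl tetradecanoate
Conditions: HF·pyridine, pyridine, THF, 0 °C to rt
Reagents that add atoms: none
Why: Fluoride-mediated cleavage of the primary silyl ether under pyridine buffering should neither open the tetrasubstituted oxirane by acid nor shift or cleave the ester as basic fluoride might.

Step 10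
Reactants: 13 (1R,4S,6R)-1-(hydroxymethyl)-2,2,6-trimethyl-7-oxabicyclo[4.1.0]heptan-4-yl tetradecanoate
Product: 14 (1S,4S,6R)-1-formyl-2,2,6-trimethyl-7-oxabicyclo[4.1.0]heptan-4-yl tetradecanoate
Conditions: Dess–Martin periodinane, NaHCO3, CH2Cl2, 0 °C to rt
Reagents that add atoms: none
Why: Dess–Martin oxidation of the primary alcohol under bicarbonate buffer gives an aldehyde without α-hydrogen, so C6 cannot epimerise.

Step 11
Reactants: 14 (1S,4S,6R)-1-formyl-2,2,6-trimethyl-7-oxabicyclo[4.1.0]heptan-4-yl tetradecanoate; 15 1-(triphenylphosphoranylidene)propan-2-one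
Product: 16 (1S,4S,6R)-2,2,6-trimethyl-1-[(1E)-3-oxobut-1-en-1-yl]-7-oxabicyclo[4.1.0]heptan-4-yl tetradecanoate (CNP0118807.1)
Conditions: toluene, 80 °C
Reagents that add atoms: 1-(triphenylphosphoranylidene)propan-2-one (15), CC(=O)C=P(c1ccccc1)(c1ccccc1)c1ccccc1
Why: Wittig olefination with a stabilised ylide should give the E-enone, and the non-enolisable, oxirane-activated aldehyde tolerates the heating its neopentyl position requires.

**Compound list**
1 | safranal (2,6,6-trimethylcyclohexa-1,3-diene-1-carbaldehyde) | CC1=C(C=O)C(C)(C)CC=C1 | starting material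
2 | (2,6,6-trimethylcyclohexa-1,3-dien-1-yl)methanol | CC1=C(CO)C(C)(C)CC=C1 | intermediate
3 | tert-butyl(dimethyl)[(2,6,6-trimethylcyclohexa-1,3-dien-1-yl)methoxy]silane | CC1=C(CO[Si](C)(C)C(C)(C)C)C(C)(C)CC=C1 | intermediate
4 | tert-butyl(dimethyl){[(1R,6S)-2,4,4-trimethyl-7-oxabicyclo[4.1.0]hept-2-en-3-yl]methoxy}silane | CC1=C(CO[Si](C)(C)C(C)(C)C)C(C)(C)C[C@@H]2O[C@H]12 | intermediate
5 | thiophenol | Sc1ccccc1 | starting material
6 | (1S,2S)-4-({[tert-butyl(dimethyl)silyl]oxy}methyl)-3,5,5-trimethyl-2-(phenylsulfanyl)cyclohex-3-en-1-ol | O[C@H]1CC(C)(C)C(CO[Si](C)(C)C(C)(C)C)=C(C)[C@@H]1Sc1ccccc1 | intermediate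
7 | myristoyl chloride (tetradecanoyl chloride) | CCCCCCCCCCCCCC(=O)Cl | starting material
8 | (1S,2S)-4-({[tert-butyl(dimethyl)silyl]oxy}methyl)-3,5,5-trimethyl-2-(phenylsulfanyl)cyclohex-3-en-1-yl tetradecanoate | CCCCCCCCCCCCCC(=O)O[C@H]1CC(C)(C)C(CO[Si](C)(C)C(C)(C)C)=C(C)[C@@H]1Sc1ccccc1 | intermediate
9 | (1S,2S)-2-(benzenesulfinyl)-4-({[tert-butyl(dimethyl)silyl]oxy}methyl)-3,5,5-trimethylcyclohex-3-en-1-yl tetradecanoate (both epimers at sulfur) | CCCCCCCCCCCCCC(=O)O[C@H]1CC(C)(C)C(CO[Si](C)(C)C(C)(C)C)=C(C)[C@@H]1S(=O)c1ccccc1 | intermediate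
10 | (1S,4S)-4-({[tert-butyl(dimethyl)silyl]oxy}methyl)-3,5,5-trimethyl-4-[(phenylsulfanyl)oxy]cyclohex-2-en-1-yl tetradecanoate (allylic benzenesulfenate, not isolated) | CCCCCCCCCCCCCC(=O)O[C@H]1CC(C)(C)[C@@](OSc2ccccc2)(CO[Si](C)(C)C(C)(C)C)C(C)=C1 | intermediate
11 | (1S,4S)-4-({[tert-butyl(dimethyl)silyl]oxy}methyl)-4-hydroxy-3,5,5-trimethylcyclohex-2-en-1-yl tetradecanoate | CCCCCCCCCCCCCC(=O)O[C@H]1CC(C)(C)[C@@](O)(CO[Si](C)(C)C(C)(C)C)C(C)=C1 | intermediate
12 | (1R,4S,6R)-1-({[tert-butyl(dimethyl)silyl]oxy}methyl)-2,2,6-trimethyl-7-oxabicyclo[4.1.0]heptan-4-yl tetradecanoate | CCCCCCCCCCCCCC(=O)O[C@H]1CC(C)(C)[C@]2(CO[Si](C)(C)C(C)(C)C)O[C@]2(C)C1 | intermediate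
13 | (1R,4S,6R)-1-(hydroxymethyl)-2,2,6-trimethyl-7-oxabicyclo[4.1.0]heptan-4-yl tetradecanoate | CCCCCCCCCCCCCC(=O)O[C@H]1CC(C)(C)[C@]2(CO)O[C@]2(C)C1 | intermediate
14 | (1S,4S,6R)-1-formyl-2,2,6-trimethyl-7-oxabicyclo[4.1.0]heptan-4-yl tetradecanoate | CCCCCCCCCCCCCC(=O)O[C@H]1CC(C)(C)[C@]2(C=O)O[C@]2(C)C1 | intermediate
15 | 1-(triphenylphosphoranylidene)propan-2-one | CC(=O)C=P(c1ccccc1)(c1ccccc1)c1ccccc1 | starting material
16 | (1S,4S,6R)-2,2,6-trimethyl-1-[(1E)-3-oxobut-1-en-1-yl]-7-oxabicyclo[4.1.0]heptan-4-yl tetradecanoate | CCCCCCCCCCCCCC(=O)O[C@H]1CC(C)(C)[C@]2(/C=C/C(C)=O)O[C@]2(C)C1 | target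

**Step count**
Total: 11 steps. Longest linear sequence: 11 steps (1 to 16).

**Steps most likely to fail**

1. Step 8 (the proposed new method).
   - What may go wrong: a 1,2-shift of the ring carbon C1 onto the C5 cation (ring contraction); reversible hydrogen-atom transfer that migrates the double bond or ends in net hydrogenation; acid-promoted opening of the oxirane once formed.
   - Fallback by known chemistry, setting out from 4 and coming back at 13:
     - LiAlH4 in Et2O at 0 °C should open the vinyl oxirane by hydride attack at the allylic C4 and give the homoallylic alcohol F1.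
     - Acylation with 7 (pyridine, DMAP, CH2Cl2) gives the homoallylic myristate F2.
     - HF·pyridine in THF frees the tetrasubstituted allylic alcohol F3.
     - Sharpless asymmetric epoxidation (Ti(OiPr)4, D-(−)-diethyl tartrate, t-BuOOH, 4 Å sieves, CH2Cl2, −20 °C) is expected to place the oxygen on the C5=C6 face trans to the ester under reagent control and give 13 directly.

2. Step 7.
   - What may go wrong: a slow [2,3]-shift into the congested C6 position, so that thermal syn-elimination of the sulfoxide toward C3 or incomplete interception of the sulfenate takes over.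
   - Fallback, setting out from 4 and coming back at 11:
     - Sodium benzeneselenolate (PhSeSePh, NaBH4, EtOH, 0 °C to rt) should open the oxirane at C4 to the trans hydroxy selenide F4.
     - Acylation with 7 (pyridine, DMAP) gives the selenide myristate F5.
     - H2O2 with pyridine in CH2Cl2 at 0 °C gives the selenoxide F6, whose [2,3]-shift runs below room temperature, well ahead of syn-elimination, to the allylic selenenate F7.
     - F7 is hydrolysed in the flask to 11 with the same trans-1,4 relationship.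

3. Step 3.
   - What may go wrong: insufficient enantiofacial discrimination on a diene whose second alkene is tetrasubstituted, together with loss of the acid-labile vinyl oxirane on handling.
   - Fallback, setting out from 6 of inadequate enantiomeric purity and coming back at 6 before step 5:
     - Enzymatic kinetic resolution with Candida antarctica lipase B and vinyl acetate in tert-butyl methyl ether at 30 °C.
     - By Kazlauskas' rule the unwanted (1R,2R)-enantiomer should be acetylated to the acetate F8.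
     - The unreacted (1S,2S)-alcohol 6 is separated by chromatography and carried on.

**Further compounds**
F1 | step 8 | (1R)-4-({[tert-butyl(dimethyl)silyl]oxy}methyl)-3,5,5-trimethylcyclohex-3-en-1-ol | O[C@H]1CC(C)(C)C(CO[Si](C)(C)C(C)(C)C)=C(C)C1
F2 | step 8 | (1R)-4-({[tert-butyl(dimethyl)silyl]oxy}methyl)-3,5,5-trimethylcyclohex-3-en-1-yl tetradecanoate | CCCCCCCCCCCCCC(=O)O[C@H]1CC(C)(C)C(CO[Si](C)(C)C(C)(C)C)=C(C)C1
F3 | step 8 | (1R)-4-(hydroxymethyl)-3,5,5-trimethylcyclohex-3-en-1-yl tetradecanoate | CCCCCCCCCCCCCC(=O)O[C@H]1CC(C)(C)C(CO)=C(C)C1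
F4 | step 7 | (1S,2S)-4-({[tert-butyl(dimethyl)silyl]oxy}methyl)-3,5,5-trimethyl-2-(phenylselanyl)cyclohex-3-en-1-ol | O[C@H]1CC(C)(C)C(CO[Si](C)(C)C(C)(C)C)=C(C)[C@@H]1[Se]c1ccccc1
F5 | step 7 | (1S,2S)-4-({[tert-butyl(dimethyl)silyl]oxy}methyl)-3,5,5-trimethyl-2-(phenylselanyl)cyclohex-3-en-1-yl tetradecanoate | CCCCCCCCCCCCCC(=O)O[C@H]1CC(C)(C)C(CO[Si](C)(C)C(C)(C)C)=C(C)[C@@H]1[Se]c1ccccc1
F6 | step 7 | (1S,2S)-2-(benzeneseleninyl)-4-({[tert-butyl(dimethyl)silyl]oxy}methyl)-3,5,5-trimethylcyclohex-3-en-1-yl tetradecanoate | CCCCCCCCCCCCCC(=O)O[C@H]1CC(C)(C)C(CO[Si](C)(C)C(C)(C)C)=C(C)[C@@H]1[Se](=O)c1ccccc1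
F7 | step 7 | (1S,4S)-4-({[tert-butyl(dimethyl)silyl]oxy}methyl)-3,5,5-trimethyl-4-[(phenylselanyl)oxy]cyclohex-2-en-1-yl tetradecanoate | CCCCCCCCCCCCCC(=O)O[C@H]1CC(C)(C)[C@@](O[Se]c2ccccc2)(CO[Si](C)(C)C(C)(C)C)C(C)=C1
F8 | step 3 | (1R,2R)-4-({[tert-butyl(dimethyl)silyl]oxy}methyl)-3,5,5-trimethyl-2-(phenylsulfanyl)cyclohex-3-en-1-yl acetate | CC(=O)O[C@@H]1CC(C)(C)C(CO[Si](C)(C)C(C)(C)C)=C(C)[C@H]1Sc1ccccc1
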